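**Retrosynthetic overview** (drimane numbering: ring A = C1–C5 and C10, ring B = C5–C10, C11 = the CH2O carbon on C9, C12 = the methylene carbon on C8)
1. The aryl ether C11–O is cut last (Mitsunobu), giving the 3β,11-diol of the 6,8(12)-diene and 7-hydroxycoumarin.
2. The 9β-CH2O / 8(12)-methylene / 6-ene array of ring B comes from a conjugated 6,8-dienoate by deconjugative protonation; the dienoate comes from a C9 enone via its dienyl triflate and carbonylation (C11 from CO).
3. Key disconnection: ring A is opened at its most congested bond, C3–C4 (carbinol carbon to the quaternary gem-dimethyl carbon), giving a monocyclic keto aldehyde; forward, a hydrogen-atom-transfer radical cyclization.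
4. Enabling feature: C4 carries two methyl groups and no hydrogen, so it is an isopropenyl group on C5 plus one hydrogen atom, i.e. a tertiary radical; C3 is a carbonyl carbon reached through C5–C10–C1–C2 (six-membered ring A), and the C5 arm and the C10 chain are trans-diequatorial on ring B.
5. Ring B is not built: it is the ring of (R)-carvone (C5 stereocentre with its isopropenyl group, C8 methyl, C9 carbonyl). C10 is made by methylation then allylation. Ring order: B (chiral pool), then A (key step).

Key step: step 4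

Assumption (remark on the chemistry): the two C6 epimers formed in step 1 are carried on together, because that carbon is planarised again in step 2; (R)-(−)-carvone and 7-hydroxycoumarin are taken as commercial.

Step 1
Reactants: 1 (R)-(−)-carvone
Product: 3 (5R)-2,6-dimethyl-5-(prop-1-en-2-yl)cyclohex-2-en-1-one (6-methylcarvone; both C6 epimers), via lithium enolate 2 (not isolated)
Conditions: LiN(iPr)2, THF, −78 °C; then MeI, −78 to 0 °C
Reagents that add atoms: iodomethane, SMILES: CI
Why: Kinetic alpha'-deprotonation of the enone and SN2 methylation of the cross-conjugated enolate (enolate alkylation); the new centre need not be controlled because it becomes an enolate carbon again in step 2.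

Step 2
Reactants: 3 (5R)-2,6-dimethyl-5-(prop-1-en-2-yl)cyclohex-2-en-1-one
Product: 5 (5S,6S)-2,6-dimethyl-5-(prop-1-en-2-yl)-6-(prop-2-en-1-yl)cyclohex-2-en-1-one, via lithium enolate 4 (not isolated)
Conditions: LiN(iPr)2, THF, −78 °C; then allyl bromide, DMPU, −78 to 0 °C
Reagents that add atoms: allyl bromide (3-bromoprop-1-ene), SMILES: C=CCBr
Why: Enolate alkylation that forms the quaternary carbon (later C10); the allyl bromide should approach the tetrasubstituted enolate anti to the neighbouring isopropenyl group, which puts the allyl group trans and the methyl group cis to it.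

Step 3
Reactants: 5 (5S,6S)-2,6-dimethyl-5-(prop-1-en-2-yl)-6-(prop-2-en-1-yl)cyclohex-2-en-1-one
Product: 6 3-[(1S,6S)-1,3-dimethyl-2-oxo-6-(prop-1-en-2-yl)cyclohex-3-en-1-yl]propanal
Conditions: PdCl2(PhCN)2 (12 mol%), CuCl2·2H2O (12 mol%), AgNO2 (6 mol%), O2 (1 atm), tBuOH/MeNO2 15:1, rt
Reagents that add atoms: dioxygen, SMILES: O=O
Why: Aldehyde-selective (anti-Markovnikov) Wacker oxidation under nitrite co-catalysis; only the monosubstituted allyl alkene is a substrate for divalent palladium here, so the 1,1-disubstituted isopropenyl group and the enone should stay intact, and no stereocentre is touched.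

Step 4
Reactants: 6 3-[(1S,6S)-1,3-dimethyl-2-oxo-6-(prop-1-en-2-yl)cyclohex-3-en-1-yl]propanal
Product: 9 (4aS,6S,8aS)-6-hydroxy-2,5,5,8a-tetramethyl-4a,5,6,7,8,8a-hexahydronaphthalen-1(4H)-one, via tertiary C4 radical 7 (not isolated), via alkoxyl radical 8 (not isolated)
Conditions: Fe(acac)3 (0.3 equiv), PhSiH3 (2.5 equiv), EtOH, 60 °C, Ar
Reagents that add atoms: none
Why: An iron hydride formed from Fe(acac)3 and PhSiH3 in EtOH should transfer a hydrogen atom to the terminal CH2 of the isopropenyl group, which creates the second methyl group and the tertiary C4 radical 7; 7 adds to the aldehyde carbon C3 to give alkoxyl radical 8, which is reduced by divalent iron and protonated by EtOH. The closest known reaction type is the iron-hydride-initiated reductive radical cyclization of alkene-tethered carbonyl compounds, supported by the classical tin-hydride cyclization of alkyl radicals onto aldehydes. Ring A closes in the 6-exo-trig mode (attack on the C=O carbon, oxygen exocyclic). The trans ring fusion is not made here but follows from the trans-diequatorial C5 arm and C10 chain set in steps 1 and 2; the new C3 centre should arise from a chair transition state with the carbonyl oxygen pseudo-equatorial, giving the equatorial 3β-alcohol, and reversible ring opening of 8 works in the same direction. The step needs hydrogen-atom transfer to the electron-neutral 1,1-disubstituted alkene rather than to the electron-poor enone (the reason for choosing Fe(acac)3) and ring closure rather than plain reduction; the aldehyde is the only acceptor that 7 can reach through a strain-free ring, since attack on the enone carbons would need a four-membered ring or a strained bridged bicycle.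

Step 5
Reactants: 9 (4aS,6S,8aS)-6-hydroxy-2,5,5,8a-tetramethyl-4a,5,6,7,8,8a-hexahydronaphthalen-1(4H)-one
Product: 10 (2S,4aS,8aS)-1,1,4a,6-tetramethyl-5-oxo-1,2,3,4,4a,5,8,8a-octahydronaphthalen-2-yl 2,2-dimethylpropanoate
Conditions: PivCl, DMAP, pyridine, CH2Cl2, 40 °C
Reagents that add atoms: pivaloyl chloride, SMILES: CC(C)(C)C(Cl)=O
Why: DMAP-catalysed acylation of the hindered equatorial alcohol with retention at C3; the pivalate has no alpha-hydrogen, so it should survive the two strong-base steps, and it is removed without an extra step in the hydride reduction of step 9.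

Step 6
Reactants: 10 (2S,4aS,8aS)-1,1,4a,6-tetramethyl-5-oxo-1,2,3,4,4a,5,8,8a-octahydronaphthalen-2-yl 2,2-dimethylpropanoate
Product: 12 (2S,4aS,8aS)-1,1,4a,6-tetramethyl-5-[(trifluoromethanesulfonyl)oxy]-1,2,3,4,4a,8a-hexahydronaphthalen-2-yl 2,2-dimethylpropanoate, via potassium dienolate 11 (not isolated)
Conditions: KN(SiMe3)2, THF, −78 °C; then PhNTf2, −78 °C to rt
Reagents that add atoms: N-phenylbis(trifluoromethanesulfonimide), SMILES: O=S(=O)(N(c1ccccc1)S(=O)(=O)C(F)(F)F)C(F)(F)F
Why: Dienol triflate formation: the alpha' carbon (C10) is quaternary, so the base can only remove a gamma-hydrogen at C6, and O-sulfonylation of the linear dienolate installs the C6=C7 double bond of the target and turns C9 into a coupling site.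

Step 7
Reactants: 12 (2S,4aS,8aS)-1,1,4a,6-tetramethyl-5-[(trifluoromethanesulfonyl)oxy]-1,2,3,4,4a,8a-hexahydronaphthalen-2-yl 2,2-dimethylpropanoate
Product: 13 methyl (4aR,6S,8aS)-6-[(2,2-dimethylpropanoyl)oxy]-2,5,5,8a-tetramethyl-4a,5,6,7,8,8a-hexahydronaphthalene-1-carboxylate
Conditions: Pd(OAc)2 (10 mol%), PPh3, CO (1 atm), MeOH, Et3N, DMF, 60 °C
Reagents that add atoms: carbon monoxide, SMILES: [C-]#[O+]; methanol, SMILES: CO
Why: Palladium-catalysed methoxycarbonylation of the alkenyl triflate (oxidative addition to zerovalent palladium, CO insertion, methanolysis) brings in C11 at the ester level; no stereocentre is touched.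

Step 8
Reactants: 13 methyl (4aR,6S,8aS)-6-[(2,2-dimethylpropanoyl)oxy]-2,5,5,8a-tetramethyl-4a,5,6,7,8,8a-hexahydronaphthalene-1-carboxylate
Product: 15 methyl (1S,4aR,6S,8aS)-6-[(2,2-dimethylpropanoyl)oxy]-5,5,8a-trimethyl-2-methylidene-1,2,4a,5,6,7,8,8a-octahydronaphthalene-1-carboxylate, via lithium dienolate 14 (not isolated)
Conditions: LiN(iPr)2, THF/DMPU, −78 °C; then AcOH, −78 °C
Reagents that add atoms: none
Why: Deconjugative protonation: the only gamma-hydrogens are on the C8 methyl group, which is cis to the ester, so deprotonation gives the cross-conjugated dienolate, and kinetic protonation at the alpha-carbon C9 from the face opposite the axial C10 methyl group should give the exocyclic methylene and the equatorial 9β-ester.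

Step 9
Reactants: 15 methyl (1S,4aR,6S,8aS)-6-[(2,2-dimethylpropanoyl)oxy]-5,5,8a-trimethyl-2-methylidene-1,2,4a,5,6,7,8,8a-octahydronaphthalene-1-carboxylate
Product: 16 (2S,4aS,5S,8aR)-5-(hydroxymethyl)-1,1,4a-trimethyl-6-methylidene-1,2,3,4,4a,5,6,8a-octahydronaphthalen-2-ol
Conditions: LiAlH4, Et2O, 0 °C to rt; aqueous NaOH work-up
Reagents that add atoms: none
Why: Hydride reduction of the methyl ester to the primary alcohol with reductive cleavage of the pivalate in the same operation; the unpolarised diene is inert to LiAlH4 and no stereocentre changes.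

Step 10
Reactants: 16 (2S,4aS,5S,8aR)-5-(hydroxymethyl)-1,1,4a-trimethyl-6-methylidene-1,2,3,4,4a,5,6,8a-octahydronaphthalen-2-ol; 17 7-hydroxy-2H-chromen-2-one (umbelliferone)
Product: 18 7-{[(1S,4aR,6S,8aS)-6-hydroxy-5,5,8a-trimethyl-2-methylidene-1,2,4a,5,6,7,8,8a-octahydronaphthalen-1-yl]methoxy}-2H-chromen-2-one
Conditions: PPh3, DIAD, THF, 0 °C to rt
Reagents that add atoms: none
Why: Mitsunobu etherification: the acidic phenol displaces the oxyphosphonium of the primary C11 alcohol by SN2, while the secondary C3 alcohol next to the gem-dimethyl carbon is too hindered to be activated, so no stereocentre is touched.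

**Compound list**
1 | (R)-(−)-carvone, (5R)-2-methyl-5-(prop-1-en-2-yl)cyclohex-2-en-1-one | CC1=CC[C@H](CC1=O)C(=C)C | starting material
2 | lithium (3R)-6-methyl-3-(prop-1-en-2-yl)cyclohexa-1,5-dien-1-olate (kinetic enolate of 1) | CC1=CC[C@H](C=C1O[Li])C(=C)C | intermediate (not isolated)
3 | (5R)-2,6-dimethyl-5-(prop-1-en-2-yl)cyclohex-2-en-1-one (both C6 epimers; C6 left undefined) | CC1=CC[C@H](C(C)C1=O)C(=C)C | intermediate
4 | lithium (3S)-2,6-dimethyl-3-(prop-1-en-2-yl)cyclohexa-1,5-dien-1-olate (enolate of 3) | CC1=CC[C@H](C(C)=C1O[Li])C(=C)C | intermediate (not isolated)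
5 | (5S,6S)-2,6-dimethyl-5-(prop-1-en-2-yl)-6-(prop-2-en-1-yl)cyclohex-2-en-1-one | C=CC[C@]1(C)C(=O)C(C)=CC[C@H]1C(C)=C | intermediate
6 | 3-[(1S,6S)-1,3-dimethyl-2-oxo-6-(prop-1-en-2-yl)cyclohex-3-en-1-yl]propanal | O=CCC[C@]1(C)C(=O)C(C)=CC[C@H]1C(C)=C | intermediate
7 | tertiary C4 radical: 2-[2,4-dimethyl-3-oxo-2-(3-oxopropyl)cyclohex-4-en-1-yl]propan-2-yl, ring stereocentres as in 6 | O=CCC[C@]1(C)C(=O)C(C)=CC[C@H]1[C](C)C | intermediate (not isolated)
8 | alkoxyl radical: the O-centred radical of 9 (oxygen on C3, all stereocentres as in 9) | CC1=CC[C@H]2C(C)(C)[C@@H]([O])CC[C@]2(C)C1=O | intermediate (not isolated)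
9 | (4aS,6S,8aS)-6-hydroxy-2,5,5,8a-tetramethyl-4a,5,6,7,8,8a-hexahydronaphthalen-1(4H)-one | CC1=CC[C@H]2C(C)(C)[C@@H](O)CC[C@]2(C)C1=O | intermediate
10 | (2S,4aS,8aS)-1,1,4a,6-tetramethyl-5-oxo-1,2,3,4,4a,5,8,8a-octahydronaphthalen-2-yl 2,2-dimethylpropanoate | CC1=CC[C@H]2C(C)(C)[C@@H](OC(=O)C(C)(C)C)CC[C@]2(C)C1=O | intermediate
11 | potassium (4aS,6S,8aS)-6-[(2,2-dimethylpropanoyl)oxy]-2,5,5,8a-tetramethyl-4a,5,6,7,8,8a-hexahydronaphthalen-1-olate (linear dienolate of 10) | CC=1C=C[C@H]2C(C)(C)[C@@H](OC(=O)C(C)(C)C)CC[C@]2(C)C=1O[K] | intermediate (not isolated)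
12 | (2S,4aS,8aS)-1,1,4a,6-tetramethyl-5-[(trifluoromethanesulfonyl)oxy]-1,2,3,4,4a,8a-hexahydronaphthalen-2-yl 2,2-dimethylpropanoate | CC=1C=C[C@H]2C(C)(C)[C@@H](OC(=O)C(C)(C)C)CC[C@]2(C)C=1OS(=O)(=O)C(F)(F)F | intermediate
13 | methyl (4aR,6S,8aS)-6-[(2,2-dimethylpropanoyl)oxy]-2,5,5,8a-tetramethyl-4a,5,6,7,8,8a-hexahydronaphthalene-1-carboxylate | CC=1C=C[C@H]2C(C)(C)[C@@H](OC(=O)C(C)(C)C)CC[C@]2(C)C=1C(=O)OC | intermediate
14 | lithium [(4aR,6S,8aS)-6-[(2,2-dimethylpropanoyl)oxy]-5,5,8a-trimethyl-2-methylidene-4a,5,6,7,8,8a-hexahydronaphthalen-1(2H)-ylidene](methoxy)methanolate (cross-conjugated dienolate of 13; enolate geometry undefined) | C=C1C=C[C@H]2C(C)(C)[C@@H](OC(=O)C(C)(C)C)CC[C@]2(C)C1=C(O[Li])OC | intermediate (not isolated)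
15 | methyl (1S,4aR,6S,8aS)-6-[(2,2-dimethylpropanoyl)oxy]-5,5,8a-trimethyl-2-methylidene-1,2,4a,5,6,7,8,8a-octahydronaphthalene-1-carboxylate | C=C1C=C[C@H]2C(C)(C)[C@@H](OC(=O)C(C)(C)C)CC[C@]2(C)[C@H]1C(=O)OC | intermediate
16 | (2S,4aS,5S,8aR)-5-(hydroxymethyl)-1,1,4a-trimethyl-6-methylidene-1,2,3,4,4a,5,6,8a-octahydronaphthalen-2-ol | C=C1C=C[C@H]2C(C)(C)[C@@H](O)CC[C@]2(C)[C@H]1CO | intermediate
17 | 7-hydroxy-2H-chromen-2-one (umbelliferone) | Oc1ccc2ccc(=O)oc2c1 | starting material
18 | 7-{[(1S,4aR,6S,8aS)-6-hydroxy-5,5,8a-trimethyl-2-methylidene-1,2,4a,5,6,7,8,8a-octahydronaphthalen-1-yl]methoxy}-2H-chromen-2-one | C=C1C=C[C@H]2C(C)(C)[C@@H](O)CC[C@]2(C)[C@H]1COc1ccc2ccc(=O)oc2c1 | target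

**Step count:** 10 steps in total; longest linear sequence 10 steps (1 to 18).

**Steps most likely to fail**

Step 4. What may go wrong: hydrogen-atom transfer to the enone instead of the isopropenyl group, reduction of radical 7 or of the aldehyde before ring closure, ring opening of 8 faster than its reduction, or incomplete facial selectivity at C3. The fallback sets out from 6 and makes the radical by halogen abstraction instead of by a metal hydride. Addition of HBr (HBr in AcOH, 0 °C) to the isopropenyl group, the classical hydrobromination of carvone-type isopropenyl groups, should give 3-[(1S,6R)-6-(2-bromopropan-2-yl)-1,3-dimethyl-2-oxocyclohex-3-en-1-yl]propanal F1. Slow addition of Bu3SnH with AIBN in benzene at 80 °C should then generate the same C4 radical in a chain process and close ring A onto the aldehyde (tin-hydride radical cyclization onto an aldehyde), so that the path comes back to the route at 9.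

Step 8. What may go wrong: deprotonation at the remote allylic C5–H instead of the C8 methyl group, protonation at the gamma-carbon (return to 13), protonation of C9 from the wrong face, or reconjugation during work-up. The fallback sets out from 13 and moves the deconjugation to the aldehyde level under non-basic enolization. LiAlH4 (Et2O, 0 °C) should give (2S,4aS,8aR)-5-(hydroxymethyl)-1,1,4a,6-tetramethyl-1,2,3,4,4a,8a-hexahydronaphthalen-2-ol F2. MnO2 (CH2Cl2, rt) should oxidise only the dienylic primary alcohol to (4aR,6S,8aS)-6-hydroxy-2,5,5,8a-tetramethyl-4a,5,6,7,8,8a-hexahydronaphthalene-1-carbaldehyde F3. Me3SiOTf and Et3N (CH2Cl2, −78 to 0 °C) can enolise only into the C8 methyl group and should give trimethyl{[(4aR,6S,8aS)-5,5,8a-trimethyl-2-methylidene-6-(trimethylsilyloxy)-4a,5,6,7,8,8a-hexahydronaphthalen-1(2H)-ylidene]methoxy}silane F4 (enol ether geometry not controlled). Mild hydrolysis (AcOH, THF/H2O, 0 °C), with alpha-protonation from the face opposite the C10 methyl group, should give (1S,4aR,6S,8aS)-6-hydroxy-5,5,8a-trimethyl-2-methylidene-1,2,4a,5,6,7,8,8a-octahydronaphthalene-1-carbaldehyde F5, which is reduced at once with NaBH4 (MeOH, −20 °C), so that the path comes back to the route at 16.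

Step 10. What may go wrong: elimination of the activated, beta-branched primary alcohol across the allylic C9–H toward a cross-conjugated triene, or slow substitution at the hindered CH2. The fallback sets out from 16 and reverses the roles of the partners, so that no substitution takes place at C11. Palladium-catalysed C–O coupling of the primary alcohol of 16 with commercial 7-bromo-2H-chromen-2-one (Pd2(dba)3, RockPhos, Cs2CO3, toluene, 90 °C; aryl-oxygen bond formation by reductive elimination from divalent palladium) should leave the hindered secondary alcohol untouched and comes back to the route at 18; no new compound is made on this path (F0).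

Further compounds
F1 | step 4 | 3-[(1S,6R)-6-(2-bromopropan-2-yl)-1,3-dimethyl-2-oxocyclohex-3-en-1-yl]propanal | O=CCC[C@]1(C)C(=O)C(C)=CC[C@H]1C(C)(C)Br
F2 | step 8 | (2S,4aS,8aR)-5-(hydroxymethyl)-1,1,4a,6-tetramethyl-1,2,3,4,4a,8a-hexahydronaphthalen-2-ol | CC=1C=C[C@H]2C(C)(C)[C@@H](O)CC[C@]2(C)C=1CO
F3 | step 8 | (4aR,6S,8aS)-6-hydroxy-2,5,5,8a-tetramethyl-4a,5,6,7,8,8a-hexahydronaphthalene-1-carbaldehyde | CC=1C=C[C@H]2C(C)(C)[C@@H](O)CC[C@]2(C)C=1C=O
F4 | step 8 | trimethyl{[(4aR,6S,8aS)-5,5,8a-trimethyl-2-methylidene-6-(trimethylsilyloxy)-4a,5,6,7,8,8a-hexahydronaphthalen-1(2H)-ylidene]methoxy}silane | C=C1C=C[C@H]2C(C)(C)[C@@H](O[Si](C)(C)C)CC[C@]2(C)C1=CO[Si](C)(C)C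
F5 | step 8 | (1S,4aR,6S,8aS)-6-hydroxy-5,5,8a-trimethyl-2-methylidene-1,2,4a,5,6,7,8,8a-octahydronaphthalene-1-carbaldehyde | C=C1C=C[C@H]2C(C)(C)[C@@H](O)CC[C@]2(C)[C@H]1C=O
F0 | step 10 | none | none
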